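**Remark:** prostanoid numbering is used throughout (C1 = ester carbon, C8–C12 = ring, C13–C20 = lower chain). Compounds 1, 2, 5 and 13 are taken as purchased.

## Analysis of the target

The target is a C20 prostanoid methyl ester built on a cross-conjugated cyclopent-2-enone (ring atoms C8–C12, C9=O, C10=C11). The ring carries an exocyclic C7=C8 double bond (E), continued by C5=C6 (Z) to the allylic acetate at C4. The quaternary C12 carries a second acetate and the (2Z,5Z)-octa-2,5-dienyl chain C13–C20.

There are two stereocentres, C4 (R) and C12 (S). Seven bonds of a flat trienone lie between them, so neither can direct the other and each needs its own source of chirality.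

Of the four alkenes with defined geometry, 5Z is the delicate one: it is conjugated to the dienone and goes to 5E with acid, nucleophiles, iodine or light. Other weak points are:
- the C12 ester, which sits β to any enolate at C8 and is lost once C8 is deprotonated;
- a free C4 hydroxyl, which is γ to the ester (lactone) and placed to add to C7;
- the skipped diene and the electrophilic dienone.

The difficulty is therefore the oxygenated (5Z,7E)-diene and its junction to C8, next to a fully substituted oxygenated carbon, in a molecule that tolerates neither strong base nor acid late in the route.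

The feature used here: O4, C4, C5, C6 and C7, with C5=C6 cis and the oxygen on C4, are atom for atom the ring of a 2-substituted furan (ring O = O4, C2 = C4, C3 = C5, C4 = C6, C5 = C7). This unit is joined to C8 by a double bond, which is the pattern a carbene at C8 leaves when it opens a furan ring.

## Retrosynthetic reasoning

**20 ⇒ 19 ⇒ 18.** The two acetates are removed separately. The C12 ester goes on last because an ester on C12 cannot survive enolate chemistry at C8; a triethylsilyl ether stands in until C8 has become sp2 and is exchanged only then (18 → 19 → 20).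

**18 ⇒ 17 ⇒ 16.** The C4 acetate comes from alcohol 17, and the C4 stereocentre from the prochiral C4 ketone of 16 by a catalyst-controlled reduction. The cut is made at C4–H because a ketone is exactly what the key step leaves on C4. No stereocentre is near, so a catalyst must control the face; the two flanking groups (CH2 and a Z-alkenyl unit) differ enough for that.

**16 ⇒ 12 + 13 (key disconnection).** C7=C8 is cut and O4 is joined back to C7. The C4–C7 segment with its oxygen becomes the aromatic ring of furan 13, which already holds C1–C7, and C8 becomes the carbene carbon of diazo ketone 12. This cut is chosen because it removes three things at once: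
- the fragile 5Z alkene, which becomes a ring bond that can only be cis;
- the C7=C8 bond next to the quaternary centre;
- the oxygen on C4.

The precursor 12 has no side chain and no geometric problem. The forward reaction must add the carbene to the free α-position of the furan, unravel the adduct, keep C8 from reacting within its own molecule, and end with 7E.

**12 ⇒ 10 ⇒ 9.** The diazo group is placed on C8, the only enolisable carbon of 10, by deacylative diazo transfer. The silyl ether of 10 comes from the tertiary alcohol 9.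

**9 ⇒ 8 ⇒ 7, and C12 back to 1.** The C9 carbonyl is traced to a carbinol (8, silyl ether 7), which makes C12 the product of a 1,2-addition to the carbonyl of 1. The purchased C9–O stereocentre sends the nucleophile to the opposite face and is then oxidised away. Chirality is thus moved from a secondary carbon to the quaternary one. The cut is at C12–C13 because C12 is the carbonyl carbon of 1.

**7 ⇒ 6 ⇒ 4 + 5; 4 ⇒ 1 + 2.** The lower chain is built on the ring. C14=C15 comes from the alkyne of 6 by cis-hydrogenation, C15–C16 from a copper coupling with 5 (which brings 17Z), and C13–C15 from 2. A complete metalated C13–C20 chain is avoided because it would react through C15; the zinc reagent from 2 delivers an unbranched CH2 at C13.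

## Alternatives that were turned down

**Alternative 1:** (textbook) cut at C7=C8 by aldol condensation. The lithium enolate of 10 would add to the enal A1, methyl (4R,5Z)-4-acetoxy-7-oxohept-5-enoate; the aldol A2 would be dehydrated to 18. Turned down for three reasons:
- A1 must carry both C4 and the 5Z alkene as a γ-acyloxy (Z)-enal. It needs its own asymmetric synthesis of about five steps, isomerises easily to the E-enal, and can lose acetate under enolate conditions.
- The union forms one bond, gives an aldol mixture, and needs a separate elimination.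
- The 5Z alkene is made early and carried through basic steps.

It is kept as a fallback only.

**Alternative 2:** cut both ring C–O bonds (C9=O, C12–O) back to the fulvene A3. Singlet oxygen would add across C9/C12 to the endoperoxide A4, and base would convert A4 to 19 (Kornblum–DeLaMare rearrangement). This is the shortest route on paper but was turned down on structure:
- A3 is flat and its only stereocentre (C4) is far from the ring, so both faces react alike and C12 would form as a 1:1 pair of epimers.
- The condensation that builds A3 from A1 favours the ring position remote from the C12 substituent and the less hindered C7=C8 geometry.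
- Singlet oxygen also has the skipped diene (ene reaction) and the side-chain diene to attack.

**Alternative 3:** cut C8–C9 and C9–C10 and take C9 from carbon monoxide. The (Z)-iodo triene A5 would undergo oxidative addition at C10–I, CO insertion, 5-exo acylpalladation at C8 and β-hydride elimination to 18. Turned down because:
- After acylpalladation the metal sits on the allylic C5–C7 unit, where syn/anti interchange erases the 5Z geometry.
- The doubly allylic C12–O bond of A5 can ionise with zerovalent palladium.
- A5 is an acyclic tertiary carbinol with three different unsaturated arms. It would need its own asymmetric synthesis and is no simpler than the product.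

Key step: step 8

## Route

Step 1
Reactants: 1 (4S)-4-(tert-butyldimethylsilyloxy)cyclopent-2-en-1-one; 2 3-bromoprop-1-yne
Product: 4 (1R,4S)-4-(tert-butyldimethylsilyloxy)-1-(prop-2-yn-1-yl)cyclopent-2-en-1-ol, via allenylzinc bromide 3 (not isolated)
Conditions: Zn dust, THF, 0 to 23 °C; aq. NH4Cl
Reagents that add atoms: none
Why: Barbier propargylation; the allenylzinc reagent adds 1,2 to the enone through its γ-carbon and so delivers the unbranched propargyl group; attack anti to the C9 silyloxy group sets C12, and the minor syn adduct is a diastereomer that should be removed by chromatography here.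

Step 2
Reactants: 4 (1R,4S)-4-(tert-butyldimethylsilyloxy)-1-(prop-2-yn-1-yl)cyclopent-2-en-1-ol; 5 (2Z)-1-bromopent-2-ene
Product: 6 (1R,4S)-4-(tert-butyldimethylsilyloxy)-1-[(5Z)-oct-5-en-2-yn-1-yl]cyclopent-2-en-1-ol
Conditions: CuI (20 mol%), Cs2CO3, DMF, 23 °C
Reagents that add atoms: none
Why: Copper-mediated coupling of a terminal alkyne with a primary allylic bromide, the standard entry to skipped enynes; substitution at CH2 should keep the 17Z geometry of 5, and the tertiary alcohol needs no protection.

Step 3
Reactants: 6 (1R,4S)-4-(tert-butyldimethylsilyloxy)-1-[(5Z)-oct-5-en-2-yn-1-yl]cyclopent-2-en-1-ol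
Product: 7 (1R,4S)-4-(tert-butyldimethylsilyloxy)-1-[(2Z,5Z)-octa-2,5-dien-1-yl]cyclopent-2-en-1-ol
Conditions: H2 (1 atm), Pd/CaCO3 poisoned with Pb(OAc)2 (Lindlar catalyst), quinoline, EtOAc, 23 °C
Reagents that add atoms: none
Why: Lindlar semi-hydrogenation; syn delivery of hydrogen to the alkyne gives 14Z, and the disubstituted ring and chain alkenes should not react on the poisoned catalyst.

Step 4
Reactants: 7 (1R,4S)-4-(tert-butyldimethylsilyloxy)-1-[(2Z,5Z)-octa-2,5-dien-1-yl]cyclopent-2-en-1-ol
Product: 8 (1R,4S)-1-[(2Z,5Z)-octa-2,5-dien-1-yl]cyclopent-2-ene-1,4-diol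
Conditions: Bu4NF, THF, 0 to 23 °C; aq. NH4Cl
Reagents that add atoms: none
Why: Fluoride cleavage of the secondary silyl ether; no stereocentre is touched.

Step 5
Reactants: 8 (1R,4S)-1-[(2Z,5Z)-octa-2,5-dien-1-yl]cyclopent-2-ene-1,4-diol
Product: 9 (4R)-4-hydroxy-4-[(2Z,5Z)-octa-2,5-dien-1-yl]cyclopent-2-en-1-one
Conditions: MnO2 (excess), CH2Cl2, 23 °C
Reagents that add atoms: none
Why: Chemoselective oxidation of the secondary allylic alcohol by MnO2 (the tertiary alcohol cannot be oxidised); the C9 stereocentre is erased after passing its information to C12, and neutral conditions avoid retro-aldol opening of the β-hydroxy ketone.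

Step 6
Reactants: 9 (4R)-4-hydroxy-4-[(2Z,5Z)-octa-2,5-dien-1-yl]cyclopent-2-en-1-one
Product: 10 (4R)-4-[(2Z,5Z)-octa-2,5-dien-1-yl]-4-(triethylsilyloxy)cyclopent-2-en-1-one
Conditions: Et3SiOTf, 2,6-lutidine, CH2Cl2, −78 to 0 °C; aq. NaHCO3
Reagents that add atoms: triethylsilyl trifluoromethanesulfonate, CC[Si](CC)(CC)OS(=O)(=O)C(F)(F)F
Why: Silylation of a hindered tertiary alcohol with a silyl triflate; the silyl ether, unlike an ester, survives enolate formation at C8 and cannot take part in carbene chemistry as a neighbouring carbonyl group.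

Step 7
Reactants: 10 (4R)-4-[(2Z,5Z)-octa-2,5-dien-1-yl]-4-(triethylsilyloxy)cyclopent-2-en-1-one
Product: 12 (4S)-5-diazo-4-[(2Z,5Z)-octa-2,5-dien-1-yl]-4-(triethylsilyloxy)cyclopent-2-en-1-one, via trifluoroacetyl ketone 11 (not isolated)
Conditions: LiN(SiMe3)2, THF, −78 °C; CF3CO2CH2CF3; aq. HCl work-up; then MsN3, Et3N, H2O, MeCN, 23 °C
Reagents that add atoms: methanesulfonyl azide, CS(=O)(=O)N=[N+]=[N-]
Why: Deacylative (Regitz-type, detrifluoroacetylative) diazo transfer, the standard way to α'-diazo enones; C8 is the only enolisable carbon, and at −78 °C the β-silyloxy enolate should be acylated faster than it loses silanolate, a loss that would in any case create an antiaromatic dienone.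

Step 8
Reactants: 12 (4S)-5-diazo-4-[(2Z,5Z)-octa-2,5-dien-1-yl]-4-(triethylsilyloxy)cyclopent-2-en-1-one; 13 methyl 3-(furan-2-yl)propanoate
Product: 16 methyl (5Z,7E)-7-[(2S)-2-[(2Z,5Z)-octa-2,5-dien-1-yl]-5-oxo-2-(triethylsilyloxy)cyclopent-3-en-1-ylidene]-4-oxohept-5-enoate, via spirocyclopropane 14 (not isolated), via spiro-2H-pyran 15 (not isolated)
Conditions: 13 (5 equiv), Rh2(OAc)4 (1 mol%), CH2Cl2, 23 °C, slow addition of 12; filtration from the catalyst; then toluene, 40 °C, dark
Reagents that add atoms: none
Why: Rh2(OAc)4 takes N2 from 12 to give an electrophilic rhodium carbene at C8, which adds to the free α-position of furan 13 (C7) and closes onto C6 to the spirocyclopropane 14; 14 is a 2-oxabicyclo[3.1.0]hexene and should open at once in a six-electron electrocyclic step (C6–C8 and C7–O cleave) to the dienedione, the known outcome of α-diazo ketones with 2-alkylfurans (carbene-induced furan ring opening). The step closes no ring of the product; the two transient rings are the cyclopropane (carbene addition) and, during the warm hold, the 2H-pyran 15 (disrotatory oxa-6π closure of O4 onto C8). C5=C6 is the former ring bond C3=C4 of the furan and can only emerge cis, so 5Z needs no reagent control. C7=C8 is set in the cyclopropane, where the C8 substituent lying exo ends trans to C6 and acyl groups of carbenes prefer exo, which places C9=O trans to C6 (7E); material with the other geometry is not lost, because in the 5Z series both geometries close reversibly to 15 and reopen, and the hold at 40 °C should funnel the mixture to 7E, in which C6 lies beside the sp3 centre C12 (substituents above and below the plane) instead of beside the in-plane C9=O. C12 is not touched and no new stereocentre is formed. The step needs the carbene to be trapped between molecules before it reacts within its own: C12 is quaternary (no 1,2-hydride shift), any 1,2-shift from C12 to C8 would put a C8=C12 bond into a ring that already holds C10=C11 and C9=O (an antiaromatic dienone), the only C–H bonds within reach of a five-membered transition state are vinylic or α to silicon, and the furan, the most electron-rich π system present, is in excess while 12 is added slowly. Regioselectivity on the furan follows from attack at the unsubstituted α-carbon, with positive charge developing on the substituted C4.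

Step 9
Reactants: 16 methyl (5Z,7E)-7-[(2S)-2-[(2Z,5Z)-octa-2,5-dien-1-yl]-5-oxo-2-(triethylsilyloxy)cyclopent-3-en-1-ylidene]-4-oxohept-5-enoate
Product: 17 methyl (4R,5Z,7E)-4-hydroxy-7-[(2S)-2-[(2Z,5Z)-octa-2,5-dien-1-yl]-5-oxo-2-(triethylsilyloxy)cyclopent-3-en-1-ylidene]hept-5-enoate
Conditions: (S)-2-methyl-CBS-oxazaborolidine (20 mol%), catecholborane, toluene, −78 °C; pH 7 buffer
Reagents that add atoms: none
Why: Corey–Bakshi–Shibata reduction; the catalyst binds the C4 carbonyl next to the small CH2 group and, with the Z-alkenyl group as the large substituent, the (S)-catalyst should deliver hydride to give 4R (by analogy with alkenyl alkyl ketones); the C9 carbonyl is cross-conjugated, flanked by two sp2 carbons and the quaternary C12, and should react more slowly.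

Step 10
Reactants: 17 methyl (4R,5Z,7E)-4-hydroxy-7-[(2S)-2-[(2Z,5Z)-octa-2,5-dien-1-yl]-5-oxo-2-(triethylsilyloxy)cyclopent-3-en-1-ylidene]hept-5-enoate
Product: 18 methyl (4R,5Z,7E)-4-acetoxy-7-[(2S)-2-[(2Z,5Z)-octa-2,5-dien-1-yl]-5-oxo-2-(triethylsilyloxy)cyclopent-3-en-1-ylidene]hept-5-enoate
Conditions: Ac2O, pyridine, DMAP (cat.), CH2Cl2, 0 °C, on crude 17
Reagents that add atoms: acetic anhydride, CC(=O)OC(C)=O
Why: Acylation of the secondary allylic alcohol, done at once so that the free C4 hydroxyl can neither lactonise onto C1 nor add to C7; the configuration at C4 is retained.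

Step 11
Reactants: 18 methyl (4R,5Z,7E)-4-acetoxy-7-[(2S)-2-[(2Z,5Z)-octa-2,5-dien-1-yl]-5-oxo-2-(triethylsilyloxy)cyclopent-3-en-1-ylidene]hept-5-enoate
Product: 19 methyl (4R,5Z,7E)-4-acetoxy-7-[(2S)-2-hydroxy-2-[(2Z,5Z)-octa-2,5-dien-1-yl]-5-oxocyclopent-3-en-1-ylidene]hept-5-enoate
Conditions: HF·pyridine, pyridine, THF, 0 to 23 °C
Reagents that add atoms: none
Why: Buffered fluoride cleavage of the tertiary silyl ether; the C12–O bond should not ionise (the cation would be an antiaromatic cyclopentadienyl-type cation), and the acetate and the 5Z alkene tolerate these mild conditions.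

Step 12
Reactants: 19 methyl (4R,5Z,7E)-4-acetoxy-7-[(2S)-2-hydroxy-2-[(2Z,5Z)-octa-2,5-dien-1-yl]-5-oxocyclopent-3-en-1-ylidene]hept-5-enoate
Product: 20 methyl (4R,5Z,7E)-4-acetoxy-7-[(2S)-2-acetoxy-2-[(2Z,5Z)-octa-2,5-dien-1-yl]-5-oxocyclopent-3-en-1-ylidene]hept-5-enoate (the target)
Conditions: Ac2O, DMAP, Et3N, CH2Cl2, 23 °C
Reagents that add atoms: acetic anhydride, CC(=O)OC(C)=O
Why: DMAP-catalysed acylation of the tertiary alcohol; C8 is now sp2, so the β-acetoxy ketone has no enolisable position from which the new ester could be eliminated.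

## Compound list

1 | (4S)-4-(tert-butyldimethylsilyloxy)cyclopent-2-en-1-one | O=C1C=C[C@@H](O[Si](C)(C)C(C)(C)C)C1 | starting material
2 | 3-bromoprop-1-yne | C#CCBr | starting material
3 | allenylzinc bromide (propa-1,2-dien-1-ylzinc bromide) | C=C=C[Zn]Br | intermediate
4 | (1R,4S)-4-(tert-butyldimethylsilyloxy)-1-(prop-2-yn-1-yl)cyclopent-2-en-1-ol | C#CC[C@]1(O)C=C[C@@H](O[Si](C)(C)C(C)(C)C)C1 | intermediate
5 | (2Z)-1-bromopent-2-ene | CC/C=C\CBr | starting material
6 | (1R,4S)-4-(tert-butyldimethylsilyloxy)-1-[(5Z)-oct-5-en-2-yn-1-yl]cyclopent-2-en-1-ol | CC/C=C\CC#CC[C@]1(O)C=C[C@@H](O[Si](C)(C)C(C)(C)C)C1 | intermediate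
7 | (1R,4S)-4-(tert-butyldimethylsilyloxy)-1-[(2Z,5Z)-octa-2,5-dien-1-yl]cyclopent-2-en-1-ol | CC/C=C\C/C=C\C[C@]1(O)C=C[C@@H](O[Si](C)(C)C(C)(C)C)C1 | intermediate
8 | (1R,4S)-1-[(2Z,5Z)-octa-2,5-dien-1-yl]cyclopent-2-ene-1,4-diol | CC/C=C\C/C=C\C[C@]1(O)C=C[C@@H](O)C1 | intermediate
9 | (4R)-4-hydroxy-4-[(2Z,5Z)-octa-2,5-dien-1-yl]cyclopent-2-en-1-one | CC/C=C\C/C=C\C[C@]1(O)C=CC(=O)C1 | intermediate
10 | (4R)-4-[(2Z,5Z)-octa-2,5-dien-1-yl]-4-(triethylsilyloxy)cyclopent-2-en-1-one | CC/C=C\C/C=C\C[C@]1(O[Si](CC)(CC)CC)C=CC(=O)C1 | intermediate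
11 | trifluoroacetyl ketone: 5-(trifluoroacetyl) derivative of 10 (C12 as in 10; C8 epimers and enol) | CC/C=C\C/C=C\C[C@]1(O[Si](CC)(CC)CC)C=CC(=O)C1C(=O)C(F)(F)F | intermediate
12 | (4S)-5-diazo-4-[(2Z,5Z)-octa-2,5-dien-1-yl]-4-(triethylsilyloxy)cyclopent-2-en-1-one | CC/C=C\C/C=C\C[C@]1(O[Si](CC)(CC)CC)C=CC(=O)C1=[N+]=[N-] | intermediate
13 | methyl 3-(furan-2-yl)propanoate | COC(=O)CCc1ccco1 | starting material
14 | spirocyclopropane: 2-oxabicyclo[3.1.0]hex-3-ene from addition of C8 of 12 across C6=C7 of 13, C8 spiro to the cyclopentenone (C12 as in 12; C6, C7, C8 as formed) | CC/C=C\C/C=C\C[C@]1(O[Si](CC)(CC)CC)C=CC(=O)C12C3OC(CCC(=O)OC)=CC23 | intermediate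
15 | spiro-2H-pyran: methyl 3-[(1S)-1-[(2Z,5Z)-octa-2,5-dien-1-yl]-4-oxo-1-(triethylsilyloxy)-6-oxaspiro[4.5]deca-2,7,9-trien-7-yl]propanoate (both configurations at the spiro carbon) | CC/C=C\C/C=C\C[C@]1(O[Si](CC)(CC)CC)C=CC(=O)C12OC(CCC(=O)OC)=CC=C2 | intermediate
16 | methyl (5Z,7E)-7-[(2S)-2-[(2Z,5Z)-octa-2,5-dien-1-yl]-5-oxo-2-(triethylsilyloxy)cyclopent-3-en-1-ylidene]-4-oxohept-5-enoate | CC/C=C\C/C=C\C[C@]1(O[Si](CC)(CC)CC)C=CC(=O)/C1=C/C=C\C(=O)CCC(=O)OC | intermediate
17 | methyl (4R,5Z,7E)-4-hydroxy-7-[(2S)-2-[(2Z,5Z)-octa-2,5-dien-1-yl]-5-oxo-2-(triethylsilyloxy)cyclopent-3-en-1-ylidene]hept-5-enoate | CC/C=C\C/C=C\C[C@]1(O[Si](CC)(CC)CC)C=CC(=O)/C1=C/C=C\[C@@H](CCC(=O)OC)O | intermediate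
18 | methyl (4R,5Z,7E)-4-acetoxy-7-[(2S)-2-[(2Z,5Z)-octa-2,5-dien-1-yl]-5-oxo-2-(triethylsilyloxy)cyclopent-3-en-1-ylidene]hept-5-enoate | CC/C=C\C/C=C\C[C@]1(O[Si](CC)(CC)CC)C=CC(=O)/C1=C/C=C\[C@@H](CCC(=O)OC)OC(C)=O | intermediate
19 | methyl (4R,5Z,7E)-4-acetoxy-7-[(2S)-2-hydroxy-2-[(2Z,5Z)-octa-2,5-dien-1-yl]-5-oxocyclopent-3-en-1-ylidene]hept-5-enoate | CC/C=C\C/C=C\C[C@]1(O)C=CC(=O)/C1=C/C=C\[C@@H](CCC(=O)OC)OC(C)=O | intermediate
20 | methyl (4R,5Z,7E)-4-acetoxy-7-[(2S)-2-acetoxy-2-[(2Z,5Z)-octa-2,5-dien-1-yl]-5-oxocyclopent-3-en-1-ylidene]hept-5-enoate | CC/C=C\C/C=C\C[C@]1(OC(C)=O)C=CC(=O)/C1=C/C=C\[C@@H](CCC(=O)OC)OC(C)=O | target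

## Step count and least certain steps

Total step count: 12. Longest linear sequence: 12 steps (1 → 20); furan 13 enters as purchased in step 8.

**Step 8 (key step).** Three processes can go wrong:
- Capture of the carbene within its own molecule (insertion into the doubly allylic C16–H bond, a shift from C12) or by a chain alkene, because the carbene carbon is shielded by the quaternary C12 and intermolecular trapping is slowed.
- Incomplete funnelling of the C7=C8 geometry, if the ring-closure/ring-opening equilibrium is slow or not one-sided.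
- Leakage of 5Z to 5E through traces of acid or rhodium during the warm hold.

Fallback, from 10 and 13, back at 16: oxidative ring opening of 13 (NBS, NaHCO3, aqueous acetone, −15 °C) would give methyl (5Z)-4,7-dioxohept-5-enoate F1. The lithium enolate of 10 (LiN(iPr)2, THF, −78 °C) would add to the aldehyde of F1 to give the aldol F2. Mesylation and elimination (MsCl, Et3N) would give 16. This uses the same furan as source of the cis-enedione but joins C7 to C8 by aldol chemistry.

**Step 7.** The C8 enolate may lose the C12 silanolate before it is acylated, or acylation next to the quaternary centre may go to oxygen, leaving nothing for the diazo transfer to act on.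

Fallback, from 10, back at 12: condensation of 10 with tert-butoxybis(dimethylamino)methane (toluene, 80 °C, no strong base) would give the enaminone F3. p-Toluenesulfonyl azide would then transfer the diazo group to C8 by cycloaddition to the enamine and fragmentation, giving 12.

**Step 9.** Three processes can go wrong:
- Poor facial selectivity, because a Z-alkenyl group next to a primary alkyl group is not an ideal pair for the catalyst.
- Competing reduction at C9 or conjugate reduction of the s-cis enone.
- Cyclisation of the free C4 hydroxyl before it is acetylated.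

Fallback, from 10, back at 18, with C4 set before the union:
- Acyl Sonogashira coupling of methyl 4-chloro-4-oxobutanoate with 3,3-diethoxyprop-1-yne (PdCl2(PPh3)2, CuI, Et3N) would give the ynone F4.
- Asymmetric transfer hydrogenation (RuCl(p-cymene)[(R,R)-TsDPEN], iPrOH) would give the propargylic alcohol F5.
- Acetylation would give F6.
- Lindlar semi-hydrogenation would give the Z-alkene F7.
- Mild acid hydrolysis of the acetal would give the enal F8 (identical with A1).
- Aldol addition of the lithium enolate of 10 to F8 would give F9 (identical with A2).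
- Mesylation and elimination would give 18.

**Step 2.** Substitution of the allylic bromide with allylic transposition (branched 1,4-enyne) or partial loss of the Z geometry in the copper coupling would contaminate the chain.

Fallback, from 4, back at 7: coupling of 4 with 1-bromopent-2-yne (CuI, Cs2CO3, DMF) would give the skipped diyne F10, for which transposition is not an issue. Semi-hydrogenation of both alkynes (H2, Lindlar catalyst, quinoline) would set 14Z and 17Z together and give 7.

## Further compounds

F1 | step 8 | methyl (5Z)-4,7-dioxohept-5-enoate | COC(=O)CCC(=O)/C=C\C=O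
F2 | step 8 | methyl (5Z)-7-hydroxy-7-[2-[(2Z,5Z)-octa-2,5-dien-1-yl]-5-oxo-2-(triethylsilyloxy)cyclopent-3-en-1-yl]-4-oxohept-5-enoate (C12 as in 10; C7 and C8 epimers) | CC/C=C\C/C=C\C[C@]1(O[Si](CC)(CC)CC)C=CC(=O)C1C(O)/C=C\C(=O)CCC(=O)OC
F3 | step 7 | (4S)-5-[(dimethylamino)methylidene]-4-[(2Z,5Z)-octa-2,5-dien-1-yl]-4-(triethylsilyloxy)cyclopent-2-en-1-one | CC/C=C\C/C=C\C[C@]1(O[Si](CC)(CC)CC)C=CC(=O)C1=CN(C)C
F4 | step 9 | methyl 7,7-diethoxy-4-oxohept-5-ynoate | COC(=O)CCC(=O)C#CC(OCC)OCC
F5 | step 9 | methyl (4R)-7,7-diethoxy-4-hydroxyhept-5-ynoate | CCOC(OCC)C#C[C@@H](CCC(=O)OC)O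
F6 | step 9 | methyl (4R)-4-acetoxy-7,7-diethoxyhept-5-ynoate | CCOC(OCC)C#C[C@@H](CCC(=O)OC)OC(C)=O
F7 | step 9 | methyl (4R,5Z)-4-acetoxy-7,7-diethoxyhept-5-enoate | CCOC(OCC)/C=C\[C@@H](CCC(=O)OC)OC(C)=O
F8 | step 9 | methyl (4R,5Z)-4-acetoxy-7-oxohept-5-enoate | O=C/C=C\[C@@H](CCC(=O)OC)OC(C)=O
F9 | step 9 | methyl (4R,5Z)-4-acetoxy-7-hydroxy-7-[2-[(2Z,5Z)-octa-2,5-dien-1-yl]-5-oxo-2-(triethylsilyloxy)cyclopent-3-en-1-yl]hept-5-enoate (C12 as in 10; C7 and C8 epimers) | CC/C=C\C/C=C\C[C@]1(O[Si](CC)(CC)CC)C=CC(=O)C1C(O)/C=C\[C@@H](CCC(=O)OC)OC(C)=O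
F10 | step 2 | (1R,4S)-4-(tert-butyldimethylsilyloxy)-1-(octa-2,5-diyn-1-yl)cyclopent-2-en-1-ol | CCC#CCC#CC[C@]1(O)C=C[C@@H](O[Si](C)(C)C(C)(C)C)C1
A1 | alternative 1 | methyl (4R,5Z)-4-acetoxy-7-oxohept-5-enoate | O=C/C=C\[C@@H](CCC(=O)OC)OC(C)=O
A2 | alternative 1 | methyl (4R,5Z)-4-acetoxy-7-hydroxy-7-[2-[(2Z,5Z)-octa-2,5-dien-1-yl]-5-oxo-2-(triethylsilyloxy)cyclopent-3-en-1-yl]hept-5-enoate (C12 as in 10; C7 and C8 epimers) | CC/C=C\C/C=C\C[C@]1(O[Si](CC)(CC)CC)C=CC(=O)C1C(O)/C=C\[C@@H](CCC(=O)OC)OC(C)=O
A3 | alternative 2 | methyl (4R,5Z)-4-acetoxy-7-[2-[(2Z,5Z)-octa-2,5-dien-1-yl]cyclopenta-2,4-dien-1-ylidene]hept-5-enoate | CC/C=C\C/C=C\CC1=CC=C/C1=C/C=C\[C@@H](CCC(=O)OC)OC(C)=O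
A4 | alternative 2 | methyl (4R,5Z)-4-acetoxy-7-[1-[(2Z,5Z)-octa-2,5-dien-1-yl]-2,3-dioxabicyclo[2.2.1]hept-5-en-7-ylidene]hept-5-enoate (both bridgehead configurations) | CC/C=C\C/C=C\CC12C=CC(OO1)/C2=C/C=C\[C@@H](CCC(=O)OC)OC(C)=O
A5 | alternative 3 | methyl (4R,5Z,7E,10Z)-4-acetoxy-11-iodo-9-[(2Z,5Z)-octa-2,5-dien-1-yl]-9-(triethylsilyloxy)undeca-5,7,10-trienoate (C9 arranged as C12 of 18) | CC/C=C\C/C=C\C[C@](O[Si](CC)(CC)CC)(/C=C\I)/C=C/C=C\[C@@H](CCC(=O)OC)OC(C)=O
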